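## Retrosynthetic overview

1. The target is the cis-(2S,3R) dihydrobenzofuran; it comes from its pentabenzyl ether 22 by hydrogenolysis, and ring B (the dihydrofuran) is closed last by an enantioselective rhodium-carbene C–H insertion that forms C2–C3 from hydrazone 20.
2. Ketone 19 comes from the aryllithium of bromide 16 (ring D) and aldehyde 15; the C7a–O–CH2Ar ether (ring C plus the future C2) comes from benzylic chloride 12.
3. Ring A is built de novo: intermolecular Michael addition of dimethyl malonate 6 to enone 5 forms C3a–C4, a Claisen (Dieckmann) closure follows, and aromatisation gives resorcylate 10. The malonate supplies C3, C3a and C7a.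
4. Enone 5 comes from 3-arylpropanal 3 (ring E) and the acetonyl ylide 4.
5. Ring order: rings C, D and E are bought; ring A is made in steps 4–5; ring B is closed in step 13.

Conventions: benzofuran numbering (O1, C2, C3, C3a, C4–C7, C7a); ring A = benzo ring, B = dihydrofuran, C = aryl on C2, D = aryl on C3, E = aryl of the side chain.

Catalyst: Rh2(PTAD)4, dirhodium tetrakis[(1-adamantyl)(N-phthalimido)acetate], is used as the enantiomer that gives the (2S,3R) series; both antipodes are commercial, and the first run shows the sense of induction.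

## Route

Step 1
Reactants: 1 methyl 3-(4-hydroxyphenyl)propanoate
Product: 2 methyl 3-[4-(benzyloxy)phenyl]propanoate
Conditions: BnBr (1.1 equiv), K2CO3, acetone, reflux
Reagents that add atoms: benzyl bromide, BrCc1ccccc1
Why: Williamson etherification of the phenoxide masks the ring E phenol as a benzyl ether that withstands base, hydride and organolithium and is removed by hydrogenolysis at the end.

Step 2
Reactants: 2 methyl 3-[4-(benzyloxy)phenyl]propanoate
Product: 3 3-[4-(benzyloxy)phenyl]propanal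
Conditions: i-Bu2AlH (1.1 equiv), CH2Cl2, −78 °C; MeOH, aq. potassium sodium tartrate
Reagents that add atoms: none
Why: Partial ester reduction stops at the tetrahedral aluminium hemiacetal at −78 °C, which releases the aldehyde only on work-up.

Step 3
Reactants: 3 3-[4-(benzyloxy)phenyl]propanal; 4 1-(triphenyl-λ5-phosphanylidene)propan-2-one
Product: 5 (3E)-6-[4-(benzyloxy)phenyl]hex-3-en-2-one
Conditions: toluene, 80 °C
Reagents that add atoms: none
Why: Wittig olefination with the stabilised, non-basic acetonyl ylide gives the (E)-enone without enolising the aldehyde.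

Step 4
Reactants: 5 (3E)-6-[4-(benzyloxy)phenyl]hex-3-en-2-one; 6 dimethyl malonate
Product: 8 methyl 6-{2-[4-(benzyloxy)phenyl]ethyl}-2,4-dioxocyclohexane-1-carboxylate, via acyclic Michael adduct 7 (not isolated)
Conditions: NaOMe (1.2 equiv), MeOH, reflux; then aq. HCl, 0 °C
Reagents that add atoms: none
Why: Intermolecular Michael addition of the malonate anion to the enone β-carbon forms the C3a–C4 bond, and the methyl-ketone enolate then closes ring A by an intramolecular Claisen (Dieckmann) condensation driven by the stable 1,3-dione enolate (olivetolate-type annulation); the stereocentres of 8 are erased in step 5.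

Step 5
Reactants: 8 methyl 6-{2-[4-(benzyloxy)phenyl]ethyl}-2,4-dioxocyclohexane-1-carboxylate
Product: 10 methyl 6-{2-[4-(benzyloxy)phenyl]ethyl}-2,4-dihydroxybenzoate, via bromo dione 9 (not isolated)
Conditions: Br2 (1.0 equiv), DMF, 0 °C; then 80 °C
Reagents that add atoms: none
Why: The enolised 1,3-dione is α-brominated far faster than the alkoxyarene, and HBr-mediated bromine migration, thermal dehydrobromination and tautomerisation (halogenation–elimination aromatisation) give the resorcylate.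

Step 6
Reactants: 10 methyl 6-{2-[4-(benzyloxy)phenyl]ethyl}-2,4-dihydroxybenzoate
Product: 11 methyl 4-(benzyloxy)-6-{2-[4-(benzyloxy)phenyl]ethyl}-2-hydroxybenzoate
Conditions: BnBr (1.05 equiv), K2CO3 (1.1 equiv), acetone, reflux
Reagents that add atoms: benzyl bromide, BrCc1ccccc1
Why: Williamson etherification is selective for the 4-OH because the 2-OH is hydrogen-bonded to the ester carbonyl and much less nucleophilic.

Step 7
Reactants: 11 methyl 4-(benzyloxy)-6-{2-[4-(benzyloxy)phenyl]ethyl}-2-hydroxybenzoate; 12 1-(benzyloxy)-4-(chloromethyl)benzene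
Product: 13 methyl 4-(benzyloxy)-2-{[4-(benzyloxy)phenyl]methoxy}-6-{2-[4-(benzyloxy)phenyl]ethyl}benzoate
Conditions: K2CO3, DMF, 70 °C
Reagents that add atoms: none
Why: Under more forcing Williamson conditions the chelated phenol is alkylated by the reactive benzylic chloride, which installs ring C and the future C2 as the ArCH2–O unit.

Step 8
Reactants: 13 fully benzylated methyl benzoate
Product: 14 [4-(benzyloxy)-2-{[4-(benzyloxy)phenyl]methoxy}-6-{2-[4-(benzyloxy)phenyl]ethyl}phenyl]methanol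
Conditions: LiAlH4, THF, 0 °C to reflux; then H2O
Reagents that add atoms: none
Why: LiAlH4 reduces even a doubly ortho-substituted benzoate to the benzylic alcohol while aryl benzyl ethers are inert (hydride reduction).

Step 9
Reactants: 14 benzylic alcohol
Product: 15 4-(benzyloxy)-2-{[4-(benzyloxy)phenyl]methoxy}-6-{2-[4-(benzyloxy)phenyl]ethyl}benzaldehyde
Conditions: Dess–Martin periodinane, CH2Cl2, rt
Reagents that add atoms: none
Why: Dess–Martin oxidation takes the primary benzylic alcohol to the aldehyde under neutral conditions without over-oxidation.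

Step 10
Reactants: 15 ring A aldehyde; 16 1,3-bis(benzyloxy)-5-bromobenzene
Product: 18 [3,5-bis(benzyloxy)phenyl][4-(benzyloxy)-2-{[4-(benzyloxy)phenyl]methoxy}-6-{2-[4-(benzyloxy)phenyl]ethyl}phenyl]methanol, via aryllithium 17 (not isolated)
Conditions: 16, n-BuLi, THF, −78 °C; then 15, −78 to 0 °C; H2O
Reagents that add atoms: none
Why: Fast bromine–lithium exchange gives the aryllithium, which adds 1,2 to the hindered but non-enolisable aldehyde; the racemic carbinol centre is removed in step 11.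

Step 11
Reactants: 18 diaryl carbinol
Product: 19 [3,5-bis(benzyloxy)phenyl][4-(benzyloxy)-2-{[4-(benzyloxy)phenyl]methoxy}-6-{2-[4-(benzyloxy)phenyl]ethyl}phenyl]methanone
Conditions: Dess–Martin periodinane, CH2Cl2, rt
Reagents that add atoms: none
Why: Dess–Martin oxidation of the doubly benzylic secondary alcohol gives the benzophenone cleanly despite the ortho substituents.

Step 12
Reactants: 19 benzophenone
Product: 20 {[3,5-bis(benzyloxy)phenyl][4-(benzyloxy)-2-{[4-(benzyloxy)phenyl]methoxy}-6-{2-[4-(benzyloxy)phenyl]ethyl}phenyl]methylidene}hydrazine (E/Z mixture)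
Conditions: N2H4·H2O (20 equiv), AcOH (cat.), n-BuOH, 110 °C
Reagents that add atoms: hydrazine (used as the monohydrate), NN
Why: Acid-catalysed condensation with a large excess of hydrazine at high temperature gives the NH2-hydrazone of the hindered ketone and suppresses azine formation; the C=N geometry is irrelevant.

Step 13
Reactants: 20 hydrazone
Product: 22 (2S,3R)-6-(benzyloxy)-2-[4-(benzyloxy)phenyl]-3-[3,5-bis(benzyloxy)phenyl]-4-{2-[4-(benzyloxy)phenyl]ethyl}-2,3-dihydro-1-benzofuran, via diaryldiazomethane 21 (not isolated)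
Conditions: MnO2 (8 equiv), CH2Cl2–MeCN, 0 °C, filter through Celite; then Rh2(PTAD)4 (1 mol%, enantiomer chosen for the 2S,3R configuration of 22), 0 °C to rt
Reagents that add atoms: none
Why: MnO2 dehydrogenates the hydrazone to the diazo compound, whose donor/donor rhodium carbene undergoes intramolecular 1,5 C–H insertion into the doubly activated O–CH2–Ar bond; the chiral carboxylate ligands select the carbene face and one enantiotopic hydrogen, which sets C2 (S) and C3 (R) together as the kinetic cis-2,3-diaryl product.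

Step 14
Reactants: 22 pentabenzyl ether
Product: 23 5-[(2S,3R)-6-hydroxy-2-(4-hydroxyphenyl)-4-[2-(4-hydroxyphenyl)ethyl]-2,3-dihydro-1-benzofuran-3-yl]benzene-1,3-diol
Conditions: H2 (1 atm), 10% Pd/C, EtOAc–MeOH, rt
Reagents that add atoms: none
Why: Hydrogenolysis removes the five aryl benzyl ethers under neutral conditions, so no acid- or base-induced ring opening can epimerise the cis centres; the hindered cyclic C2–O bond reacts much more slowly and the reaction is stopped at full debenzylation.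

## Compound list

1 | methyl 3-(4-hydroxyphenyl)propanoate | COC(=O)CCc1ccc(O)cc1 | starting material
2 | methyl 3-[4-(benzyloxy)phenyl]propanoate | COC(=O)CCc1ccc(OCc2ccccc2)cc1 | intermediate
3 | 3-[4-(benzyloxy)phenyl]propanal | O=CCCc1ccc(OCc2ccccc2)cc1 | intermediate
4 | 1-(triphenyl-λ5-phosphanylidene)propan-2-one | CC(=O)C=P(c1ccccc1)(c1ccccc1)c1ccccc1 | starting material
5 | (3E)-6-[4-(benzyloxy)phenyl]hex-3-en-2-one | CC(=O)/C=C/CCc1ccc(OCc2ccccc2)cc1 | intermediate
6 | dimethyl malonate | COC(=O)CC(=O)OC | starting material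
7 | dimethyl 2-{1-[4-(benzyloxy)phenyl]-5-oxohexan-3-yl}propanedioate (racemic, not isolated) | COC(=O)C(C(=O)OC)C(CCc1ccc(OCc2ccccc2)cc1)CC(C)=O | intermediate
8 | methyl 6-{2-[4-(benzyloxy)phenyl]ethyl}-2,4-dioxocyclohexane-1-carboxylate (keto/enol tautomers, stereoisomer mixture) | COC(=O)C1C(CCc2ccc(OCc3ccccc3)cc2)CC(=O)CC1=O | intermediate
9 | methyl 3-bromo-6-{2-[4-(benzyloxy)phenyl]ethyl}-2,4-dioxocyclohexane-1-carboxylate (stereoisomer mixture, not isolated) | COC(=O)C1C(CCc2ccc(OCc3ccccc3)cc2)CC(=O)C(Br)C1=O | intermediate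
10 | methyl 6-{2-[4-(benzyloxy)phenyl]ethyl}-2,4-dihydroxybenzoate | COC(=O)c1c(O)cc(O)cc1CCc1ccc(OCc2ccccc2)cc1 | intermediate
11 | methyl 4-(benzyloxy)-6-{2-[4-(benzyloxy)phenyl]ethyl}-2-hydroxybenzoate | COC(=O)c1c(O)cc(OCc2ccccc2)cc1CCc1ccc(OCc2ccccc2)cc1 | intermediate
12 | 1-(benzyloxy)-4-(chloromethyl)benzene | ClCc1ccc(OCc2ccccc2)cc1 | starting material
13 | methyl 4-(benzyloxy)-2-{[4-(benzyloxy)phenyl]methoxy}-6-{2-[4-(benzyloxy)phenyl]ethyl}benzoate | COC(=O)c1c(OCc2ccc(OCc3ccccc3)cc2)cc(OCc2ccccc2)cc1CCc1ccc(OCc2ccccc2)cc1 | intermediate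
14 | [4-(benzyloxy)-2-{[4-(benzyloxy)phenyl]methoxy}-6-{2-[4-(benzyloxy)phenyl]ethyl}phenyl]methanol | OCc1c(OCc2ccc(OCc3ccccc3)cc2)cc(OCc2ccccc2)cc1CCc1ccc(OCc2ccccc2)cc1 | intermediate
15 | 4-(benzyloxy)-2-{[4-(benzyloxy)phenyl]methoxy}-6-{2-[4-(benzyloxy)phenyl]ethyl}benzaldehyde | O=Cc1c(OCc2ccc(OCc3ccccc3)cc2)cc(OCc2ccccc2)cc1CCc1ccc(OCc2ccccc2)cc1 | intermediate
16 | 1,3-bis(benzyloxy)-5-bromobenzene | Brc1cc(OCc2ccccc2)cc(OCc2ccccc2)c1 | starting material
17 | [3,5-bis(benzyloxy)phenyl]lithium (not isolated) | [Li]c1cc(OCc2ccccc2)cc(OCc2ccccc2)c1 | intermediate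
18 | [3,5-bis(benzyloxy)phenyl][4-(benzyloxy)-2-{[4-(benzyloxy)phenyl]methoxy}-6-{2-[4-(benzyloxy)phenyl]ethyl}phenyl]methanol (racemic) | OC(c1cc(OCc2ccccc2)cc(OCc2ccccc2)c1)c1c(OCc2ccc(OCc3ccccc3)cc2)cc(OCc2ccccc2)cc1CCc1ccc(OCc2ccccc2)cc1 | intermediate
19 | [3,5-bis(benzyloxy)phenyl][4-(benzyloxy)-2-{[4-(benzyloxy)phenyl]methoxy}-6-{2-[4-(benzyloxy)phenyl]ethyl}phenyl]methanone | O=C(c1cc(OCc2ccccc2)cc(OCc2ccccc2)c1)c1c(OCc2ccc(OCc3ccccc3)cc2)cc(OCc2ccccc2)cc1CCc1ccc(OCc2ccccc2)cc1 | intermediate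
20 | hydrazone of 19 (E/Z mixture) | NN=C(c1cc(OCc2ccccc2)cc(OCc2ccccc2)c1)c1c(OCc2ccc(OCc3ccccc3)cc2)cc(OCc2ccccc2)cc1CCc1ccc(OCc2ccccc2)cc1 | intermediate
21 | diazo compound from 20, [3,5-bis(benzyloxy)phenyl](aryl)diazomethane (not isolated) | [N-]=[N+]=C(c1cc(OCc2ccccc2)cc(OCc2ccccc2)c1)c1c(OCc2ccc(OCc3ccccc3)cc2)cc(OCc2ccccc2)cc1CCc1ccc(OCc2ccccc2)cc1 | intermediate
22 | (2S,3R)-6-(benzyloxy)-2-[4-(benzyloxy)phenyl]-3-[3,5-bis(benzyloxy)phenyl]-4-{2-[4-(benzyloxy)phenyl]ethyl}-2,3-dihydro-1-benzofuran (cis) | c1ccccc1COc1ccc(CCc2cc(OCc4ccccc4)cc3c2[C@@H](c2cc(OCc4ccccc4)cc(OCc4ccccc4)c2)[C@@H](c2ccc(OCc4ccccc4)cc2)O3)cc1 | intermediate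
23 | 5-[(2S,3R)-6-hydroxy-2-(4-hydroxyphenyl)-4-[2-(4-hydroxyphenyl)ethyl]-2,3-dihydro-1-benzofuran-3-yl]benzene-1,3-diol (cis) | Oc1ccc(CCc2cc(O)cc3c2[C@@H](c2cc(O)cc(O)c2)[C@@H](c2ccc(O)cc2)O3)cc1 | target

## Step count and risks

Total steps: 14. Longest linear sequence: 14 steps (1 to 23); compounds 4, 6, 12 and 16 are bought.

The three steps most likely to fail are steps 5, 12 and 13.

Step 5 (aromatisation). Bromine could attack the electron-rich rings, or the HBr formed could cleave the benzyl ether at 80 °C. The fallback avoids the dione altogether. It sets out from benzylic chloride 12 and comes back to the route at ester 13. Commercial methyl 2,4-dihydroxy-6-methylbenzoate F1 is benzylated selectively at the 4-OH (BnBr, K2CO3, acetone) to methyl 4-(benzyloxy)-2-hydroxy-6-methylbenzoate F2. Alkylation of the chelated phenol with 12 (K2CO3, DMF, 70 °C) gives methyl 4-(benzyloxy)-2-{[4-(benzyloxy)phenyl]methoxy}-6-methylbenzoate F3. Lateral deprotonation of the ortho-methyl group with LiN(i-Pr)2 (THF, −78 °C) and alkylation of the ester-stabilised benzylic anion with a second equivalent of 12 forms the CH2–CH2 bridge and gives 13.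

Step 12 (hydrazone). The ketone carries two ortho substituents and may resist condensation. The fallback sets out from aldehyde 15 and comes back at hydrazone 20. Aldehyde 15 is condensed with NH2OH·HCl (pyridine, EtOH) to the aldoxime F4, which is dehydrated (Ac2O, reflux) to the benzonitrile F5. Addition of aryllithium 17 (from 16 and n-BuLi, THF, −78 °C to rt; MeOH quench) to the linear, sterically undemanding nitrile gives the N–H ketimine F6. Transimination with N2H4·H2O and catalytic AcOH in EtOH at 60 °C exchanges NH for N–NH2 with loss of ammonia and gives 20.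

Step 13 (C–H insertion). The doubly ortho-substituted diazo compound may form the carbene slowly, insertion into the benzylic CH2 next to ring E (an indane) may compete, and the ee may fall short. The fallback sets out from ketone 19 and comes back at target 23. Phosphazene base P4-t-Bu (toluene, rt to 80 °C) generates the carbanion of the ArCH2–O group, which adds to the ketone in an intramolecular aldol-type reaction to give the 3-hydroxy-2,3-dihydrobenzofuran F7. Catalytic TsOH dehydrates it to the 2,3-diarylbenzofuran F8. Hydrogenation over Pd(OH)2/C (H2, 5–10 bar, EtOAc–MeOH) adds hydrogen syn across C2=C3 and removes the five benzyl groups, giving the racemic cis pentaphenol F9. Preparative chiral HPLC on an amylose tris(3,5-dimethylphenylcarbamate) phase then gives 23.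

## Further compounds

F1 | step 5 | methyl 2,4-dihydroxy-6-methylbenzoate | COC(=O)c1c(C)cc(O)cc1O
F2 | step 5 | methyl 4-(benzyloxy)-2-hydroxy-6-methylbenzoate | COC(=O)c1c(C)cc(OCc2ccccc2)cc1O
F3 | step 5 | methyl 4-(benzyloxy)-2-{[4-(benzyloxy)phenyl]methoxy}-6-methylbenzoate | COC(=O)c1c(C)cc(OCc2ccccc2)cc1OCc1ccc(OCc2ccccc2)cc1
F4 | step 12 | (E)-oxime of aldehyde 15 | O/N=C/c1c(OCc2ccc(OCc3ccccc3)cc2)cc(OCc2ccccc2)cc1CCc1ccc(OCc2ccccc2)cc1
F5 | step 12 | 4-(benzyloxy)-2-{[4-(benzyloxy)phenyl]methoxy}-6-{2-[4-(benzyloxy)phenyl]ethyl}benzonitrile | N#Cc1c(OCc2ccc(OCc3ccccc3)cc2)cc(OCc2ccccc2)cc1CCc1ccc(OCc2ccccc2)cc1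
F6 | step 12 | N–H ketimine corresponding to ketone 19 | N=C(c1cc(OCc2ccccc2)cc(OCc2ccccc2)c1)c1c(OCc2ccc(OCc3ccccc3)cc2)cc(OCc2ccccc2)cc1CCc1ccc(OCc2ccccc2)cc1
F7 | step 13 | 6-(benzyloxy)-2-[4-(benzyloxy)phenyl]-3-[3,5-bis(benzyloxy)phenyl]-4-{2-[4-(benzyloxy)phenyl]ethyl}-2,3-dihydro-1-benzofuran-3-ol (racemic, diastereomer mixture) | OC1(c2cc(OCc3ccccc3)cc(OCc3ccccc3)c2)c2c(CCc3ccc(OCc4ccccc4)cc3)cc(OCc3ccccc3)cc2OC1c1ccc(OCc2ccccc2)cc1
F8 | step 13 | 6-(benzyloxy)-2-[4-(benzyloxy)phenyl]-3-[3,5-bis(benzyloxy)phenyl]-4-{2-[4-(benzyloxy)phenyl]ethyl}-1-benzofuran | c1ccccc1COc1ccc(CCc2cc(OCc3ccccc3)cc3oc(-c4ccc(OCc5ccccc5)cc4)c(-c4cc(OCc5ccccc5)cc(OCc5ccccc5)c4)c23)cc1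
F9 | step 13 | racemic cis pentaphenol (1:1 mixture of 23 and its enantiomer) | Oc1ccc(CCc2cc(O)cc3c2[C@@H](c2cc(O)cc(O)c2)[C@@H](c2ccc(O)cc2)O3)cc1.Oc1ccc(CCc2cc(O)cc3c2[C@H](c2cc(O)cc(O)c2)[C@H](c2ccc(O)cc2)O3)cc1
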